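## Analysis of the target

Artonin C is built on one carbocycle, a 1-methylcyclohexene, numbered here C1 (methyl-bearing alkene carbon), C2 (alkene CH), C3, C4, C5 and C6 (CH2). C3 carries ring A, a 2,6-dihydroxyphenyl ring whose 3-position holds the chalcone carbonyl that leads on to ring D (2,4-dihydroxyphenyl); C4 carries the aroyl group of ring B, a 2,4-dihydroxy-3-[(E)-3-methylbut-1-enyl]phenyl ring; C5 carries ring C, a 2,4-dihydroxyphenyl ring. The three stereocentres C3, C4 and C5 are contiguous: ring A and the aroyl group are cis (C3/C4), the aroyl group and ring C are trans (C4/C5), and in this numbering the configuration is 3S,4R,5S. C4 lies alpha to an aryl ketone, and the 3,4-cis arrangement is the one that can drift to the 3,4-trans-4,5-cis isomer under base. Eight free phenols, a 2'-hydroxychalcone that can close to a flavanone, an ortho-hydroxystyrene on ring B and a ketone flanked by ortho-phenols restrict the endgame to mild base and mild acid. The difficulty is to set C3/C4 cis and C4/C5 trans in one enantiomeric series on three crowded aryl-bearing carbons, and to bring in four resorcinol-type rings without confusing them. The strategy rests on C5 and C6: C5 is benzylic to ring C, the most easily oxidised arene once it is a bis-ether, and C6–C1–C2 is an allyl unit, so the C5–C6 bond can be made by moving C5 from C2 to C6. The isomer with a C2–C5 bond is a vinylcyclobutane fused through C3–C4 to a dihydrocoumarin built on ring A, and a lactone that spans a four-membered ring in this way holds C3 and C4 cis.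

## Retrosynthetic reasoning

**33 from 32.** The last operation removes only acetal protecting groups. All eight phenols travel as alkoxymethyl ethers, because these withstand organolithium reagents, aqueous base, a one-electron reductant and one-electron oxidation, and then leave together under mild acid. One of them, on ring A, is a menthyl-derived analogue of the methoxymethyl group and doubles as the chiral handle.

**32 from 30 and 31.** The chalcone C=C bond is cut by a Claisen–Schmidt disconnection. It is made late because an enone would survive neither the aryllithium nor the radical-cation step, and both halves are then simple: methyl ketone 30 and aldehyde 31.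

**30 from 29 from 28.** These are protecting-group adjustments. The phenol set free from the lactone is capped (29) so that it cannot deactivate the methyl ketone as a para-phenoxide, and the ketal is hydrolysed (30).

**28 from 20 and 26.** The bond between the C4 carbonyl carbon and ring B is cut. In the forward sense aryllithium 27, made from 26, opens lactone 20. The lactone is the acyl donor and also the device that has held C3 and C4 cis; opening it breaks no bond at a stereocentre.

**20 from 19 (key disconnection).** The C5–C6 bond is cut and C5 is reconnected to C2. This turns the cyclohexene into the isopropenylcyclobutane 19, still fused to the ring A dihydrocoumarin. The gain is that C3/C4 are fixed cis by the four/six ring fusion, and the configurations at C2 and C5 of 19 do not matter. The forward reaction must break only C2–C5 and reclose C6 on C5 trans to the lactone carbonyl.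

**19 from 18 from 16.** In 19 the ring A carbon C3 sits next to the lactone carbon C4, and the two aryl-bearing carbons C3 and C5 are diagonal. A photocycloaddition of a coumarin C3=C4 bond with a styrenyl C5=C2 bond must therefore join C5 to the lactone alpha-carbon C4. Without a tether the usual triplet biradical course gives the opposite orientation, because the two aryl-stabilised radical centres bond last and end up adjacent; a diene partner would in addition be attacked at its terminal CH2. The orientation is therefore enforced by a temporary ether bond from the ortho oxygen of ring C to C4, which in 16 is part of a dihydrobenzofuran. It is cut reductively through enolate 17, and the phenol that appears in 18 is the one the target needs on ring C; it is capped to give 19.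

**16 from 15.** The two cyclobutane bonds C4–C5 and C2–C3 are cut. Forward, this is an intramolecular [2+2] photocycloaddition of the 3-aryloxycoumarin 15, in which the three-atom oxygen–aryl link lets C5 reach only C4. Because the menthyl acetal is already in the molecule, the two faces of the coumarin lead to diastereomers and not to enantiomers, so the absolute configuration of 16 is fixed by a separation at this point.

**15 from 7 and 13.** The lactone C–O bond and the coumarin C3=C4 bond are cut, which is an ester condensation of salicylaldehyde 7 with aryloxyacetic acid 13 through aryl ester 14. Building the coumarin from an aryloxyacetic acid costs no step compared with a plain two-carbon unit and installs the tether.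

**7 from 1 via 2, 3, 4 and 6.** The formyl group is introduced through aryllithium 5 by directed lithiation between two alkoxymethoxy groups, which is unambiguous. The ketal is put on before any acid-sensitive alkene exists. The phenol that will become the lactone oxygen is masked by a fluoride-labile silylethoxymethyl group so that it can be freed alone.

**13 from 10 and 11, 10 from 9, 9 from 8.** The diene is cut at its styrenyl double bond (Wittig reaction of 10 with ylide 12, made from 11). The acetic acid arm comes from phenoxide alkylation, and the two phenols of 8 are told apart by chelation.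

**26 from 22 and 25, 22 from 21, 25 from 23 and 24, 31 from 8.** The E-alkenyl side chain of ring B is cut at the aryl–alkenyl bond (Suzuki–Miyaura coupling of 22 with 25). Boronate 25 comes from hydroboration of alkyne 23 with 24. The symmetry of 26 makes either lithiation site the right one.

## Alternatives that were turned down

Alternative 1: The ring would be cut at C2–C3 and C4–C5. The two-carbon partner is the 3,4-bond of flavylium cation A1 (ring A as benzo ring, ring B as 2-aryl group), so the C3/C4 cis relation is held in a ring; the four-carbon partner is silyl diene A2. Forward, A1 paired with a chiral phosphate anion is attacked at its 4-position by the silicon-bearing carbon of A2, the enol ether carbon then closes on the ring C-stabilised allyl cation, and water opens the oxocarbenium ion to the hydroxy ketone A3.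
- For it: one step forms two C–C bonds, the ring and all three stereocentres with the ring B ketone already in place, and protodesilylation of the allylsilane would later move the alkene into C1=C2. On convergence and step count it is stronger than the chosen route.
- Against it: the annulation is stepwise and cationic, so C5 is set in a second closure far from the counter-ion. Face control of a cation with a doubly ortho-substituted 2-aryl group and a peri silyloxy group by ion pairing is unproven. Silyl ethers must survive a cationic, aqueous medium. A3 still needs bromide-to-acetyl exchange beside a ketone, and an aldol condensation under base with aryl silyl ethers.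
- In its place the chosen route offers bond formation in a fixed intramolecular order, configuration held by ring fusion and not by ion pairing, and base-stable acetal protection.

Alternative 2: The ring would be cut at C4–C5 and C6–C1. Aroylpyrone A4 (ring A on the pyrone, ring B in the aroyl group) would add styrene A5 under Yb(OTf)3 and a BINOL ligand, chelated by the two carbonyl groups, to give the bridged lactone A6.
- For it: the inverse-demand cycloaddition is polarity-matched, regiochemically reliable and well suited to two-point Lewis acid binding. Taken alone it is probably the most dependable key step of the four.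
- Against it: in A6, C4 is a quaternary bridgehead with an extra carboxyl group and C3 is an alkene carbon. Opening the bridge and losing CO2 makes C4 enolisable, and C3 would have to be created afterwards by moving a double bond or by reduction. Only C5 of the three stereocentres comes out of the key step, and the less stable C3/C4 cis relation would depend on an uncontrolled late protonation.
- The chosen route sets C3/C4 by a ring fusion and sets C5 relative to them.

Alternative 3: Both bonds to C4 (C3–C4 and C4–C5) would be cut. Aroylacetate A8 would add twice to the cross-conjugated dienone A7 under a cinchona-derived catalyst to give cyclohexanone A9.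
- For it: plain ionic chemistry without photochemistry, with ring B carried in and the C3/C5 trans relation set. The individual operations are at least as reliable as those of the chosen route.
- Against it: C4 is quaternary in A9. Removing the allyl ester creates the C4 stereocentre by enol protonation, which can give the wrong epimer. The C1 ketone and C2 sulfone then have to be turned into the methyl-bearing alkene in several steps beside an epimerisable aryl ketone.
- The chosen route keeps C4 locked in a lactone until the aroyl group is on, and the alkene arises in its final place in the key step.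

Key step: step 13

## Remarks and assumptions

- C1–C6 keep the cyclohexene numbering in every intermediate, including the cyclobutanes; rings A–D are as defined above.
- Assumption: (−)-chloromethyl menthyl ether, (2-methylallyl)triphenylphosphonium chloride, 2-iodoresorcinol and pinacolborane are purchasable.
- Assumption: in 16–19 the isopropenyl group on C2 is drawn trans to ring C. This centre becomes trigonal in step 13, so the epimer, if formed, is carried along.
- Remark: step 10 is planned without facial control. The diastereomer of 16 with the mirror-image pentacyclic core (same menthyl group) forms alongside it, is removed by chromatography and takes no further part, so at most half of 15 can become 16.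

## Route

Step 1
Reactants: 1 2,4-dihydroxyacetophenone
Product: 2 1-[2-hydroxy-4-{[2-(trimethylsilyl)ethoxy]methoxy}phenyl]ethan-1-one
Conditions: SEMCl (1.05 equiv), iPr2NEt, CH2Cl2, 0 °C → rt
Reagents that add atoms: 2-(trimethylsilyl)ethoxymethyl chloride, C[Si](C)(C)CCOCCl
Why: Williamson-type alkoxymethylation; the 4-hydroxyl is not chelated to the acetyl group and is the more acidic phenol, so it should react alone, and the SEM group can later be removed by fluoride without touching the other acetals.

Step 2
Reactants: 2 1-[2-hydroxy-4-{[2-(trimethylsilyl)ethoxy]methoxy}phenyl]ethan-1-one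
Product: 3 1-[2-({[(1R,2S,5R)-2-isopropyl-5-methylcyclohexyl]oxy}methoxy)-4-{[2-(trimethylsilyl)ethoxy]methoxy}phenyl]ethan-1-one
Conditions: (−)-chloromethyl menthyl ether, NaH, DMF, 0 °C → rt
Reagents that add atoms: (−)-chloromethyl menthyl ether, ClCO[C@@H]1C[C@H](C)CC[C@H]1C(C)C
Why: Williamson ether synthesis on the chelated phenoxide with an alpha-chloro ether; the menthyloxymethyl group behaves like a methoxymethyl ether later, directs the lithiation of step 4 and turns the two mirror-image cyclobutane cores of step 10 into diastereomers.

Step 3
Reactants: 3 the acetophenone bis-acetal of step 2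
Product: 4 2-methyl-2-[2-(menthyloxymethoxy)-4-{[2-(trimethylsilyl)ethoxy]methoxy}phenyl]-1,3-dioxolane
Conditions: (TMSOCH2)2, TMSOTf (cat.), CH2Cl2, −78 → −20 °C; pyridine quench
Reagents that add atoms: 1,2-bis(trimethylsilyloxy)ethane, C[Si](C)(C)OCCO[Si](C)(C)C
Why: Noyori acetalisation, aprotic and cold, should leave both alkoxymethyl ethers intact; the ketal hides the acetyl group from butyllithium, SmI2 and the aryllithium of step 17, and is installed before any acid-sensitive alkene is present.

Step 4
Reactants: 4 the ketal of step 3
Product: 6 2-(menthyloxymethoxy)-3-(2-methyl-1,3-dioxolan-2-yl)-6-{[2-(trimethylsilyl)ethoxy]methoxy}benzaldehyde, via aryllithium 5 (not isolated)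
Conditions: n-BuLi, THF, 0 °C; DMF, −78 → 0 °C; aq. NH4Cl
Reagents that add atoms: N,N-dimethylformamide, CN(C)C=O
Why: Directed ortho-metalation; the carbon between the two alkoxymethoxy groups is the only one activated by both, and the aryllithium is formylated by DMF, so the regiochemistry is unambiguous.

Step 5
Reactants: 6 the benzaldehyde of step 4
Product: 7 6-hydroxy-2-(menthyloxymethoxy)-3-(2-methyl-1,3-dioxolan-2-yl)benzaldehyde
Conditions: Bu4NF, THF, 60 °C; aq. NH4Cl
Reagents that add atoms: none
Why: Fluoride-induced fragmentation of the SEM ether (attack at silicon, loss of ethene and formaldehyde); the phenoxide ortho to the formyl group is a good leaving group, and the menthyloxymethyl ether and the ketal are inert to fluoride.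

Step 6
Reactants: 8 2,4-dihydroxybenzaldehyde
Product: 9 2-hydroxy-4-(methoxymethoxy)benzaldehyde
Conditions: MOMCl (1.1 equiv), K2CO3, acetone, rt
Reagents that add atoms: chloromethyl methyl ether, COCCl
Why: Selective Williamson alkoxymethylation of the 4-hydroxyl; the 2-hydroxyl is chelated to the aldehyde and stays free for the next step.

Step 7
Reactants: 9 2-hydroxy-4-(methoxymethoxy)benzaldehyde
Product: 10 [2-formyl-5-(methoxymethoxy)phenoxy]acetic acid
Conditions: ClCH2CO2H, NaOH, H2O, 80 °C; then HCl to pH 3–4, 0 °C
Reagents that add atoms: chloroacetic acid, OC(=O)CCl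
Why: Williamson synthesis of an aryloxyacetic acid; as the carboxylate the methylene is not acidic enough to condense with the neighbouring aldehyde, and the methoxymethyl ether is stable to base and to brief cold acidification.

Step 8
Reactants: 10 [2-formyl-5-(methoxymethoxy)phenoxy]acetic acid; 11 (2-methylallyl)triphenylphosphonium chloride
Product: 13 {2-[(1E)-3-methylbuta-1,3-dien-1-yl]-5-(methoxymethoxy)phenoxy}acetic acid, via phosphorus ylide 12 (not isolated)
Conditions: 11 (2.2 equiv), NaN(SiMe3)2 (2.2 equiv), THF, 0 °C; then 10, −78 °C → rt
Reagents that add atoms: none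
Why: Wittig olefination with a semi-stabilised allylic ylide, one equivalent of which is spent on the carboxylic acid; the E isomer is drawn, and any Z isomer can be carried on because the triplet state of step 10 equilibrates this double bond.

Step 9
Reactants: 7 6-hydroxy-2-(menthyloxymethoxy)-3-(2-methyl-1,3-dioxolan-2-yl)benzaldehyde; 13 the dienyl aryloxyacetic acid of step 8
Product: 15 5-(menthyloxymethoxy)-6-(2-methyl-1,3-dioxolan-2-yl)-3-{2-[(1E)-3-methylbuta-1,3-dien-1-yl]-5-(methoxymethoxy)phenoxy}-2H-chromen-2-one, via aryl ester 14 (not isolated)
Conditions: EDC·HCl, DMAP, CH2Cl2, 0 °C → rt; then DBU, rt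
Reagents that add atoms: none
Why: Steglich esterification of the salicylaldehyde phenol, then base-mediated intramolecular Knoevenagel condensation (a Perkin-type coumarin synthesis); this closes the ring A coumarin and places the ring C oxygen on the future C4, all without acid or heat.

Step 10
Reactants: 15 the 3-aryloxycoumarin of step 9
Product: 16 pentacyclic photoadduct: cyclobutane C2–C3–C4–C5 cis-fused at C3–C4 to the ring A dihydrocoumarin and at C4–C5 to a dihydrobenzofuran made of ring C and the tether oxygen on C4, isopropenyl on C2, configuration as in the SMILES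
Conditions: [Ir(dF(CF3)ppy)2(dtbbpy)]PF6 (1 mol%), degassed MeCN (0.01 M), 450 nm LED, rt; chromatography on silica
Reagents that add atoms: none
Why: Triplet-sensitised intramolecular [2+2] photocycloaddition: through the three-atom oxygen–aryl link the styrenyl carbon C5 can reach only C4 (five-membered ring, rule of five), and the benzylic/allylic 1,4-biradical then closes at the near allyl terminus C2, the lactone spanning the new four-membered ring in the cis fashion that sets C3 and C4 cis. The remote menthyl group is not expected to favour one face of the coumarin, so the adduct with the mirror-image pentacyclic core forms alongside 16; the shared menthyl group makes the two separable diastereomers, chromatography removes the unwanted one, and this separation fixes the absolute configuration.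

Step 11
Reactants: 16 the pentacyclic photoadduct
Product: 18 isopropenylcyclobutane fused to the ring A dihydrocoumarin bearing hydrogen on C4 and a 2-hydroxy-4-(methoxymethoxy)phenyl group on C5, via samarium enolate 17 (not isolated)
Conditions: SmI2 (2.5 equiv), HMPA, MeOH, THF, −78 → 0 °C
Reagents that add atoms: none
Why: Reductive cleavage of an alpha-aryloxy carbonyl compound by SmI2: electron transfer to the lactone carbonyl expels the aryloxide from C4, and a second electron gives enolate 17, which methanol protonates at C4 on the convex face that the oxygen left, so the strongly preferred cis four/six fusion is kept. The freed ring C phenoxide lies trans to the carbonyl across the cyclobutane and so should not take over the acyl group.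

Step 12
Reactants: 18 the phenol of step 11
Product: 19 key-step precursor: the isopropenylcyclobutane fused to the ring A dihydrocoumarin, with 2,4-bis(methoxymethoxy)phenyl on C5
Conditions: MOMCl, iPr2NEt, CH2Cl2, 0 °C → rt
Reagents that add atoms: chloromethyl methyl ether, COCCl
Why: Alkoxymethylation of the phenol; ring C must be a dialkoxybenzene so that one-electron oxidation gives a radical cation and not a phenoxyl radical, and the mild amine base leaves the lactone closed.

Step 13
Reactants: 19 the isopropenylcyclobutane
Product: 20 cis-fused 9-methyl-6a,7,8,10a-tetrahydrobenzo[c]chromen-6-one carrying ring C on C5 trans to the lactone carbonyl, the ketal and the menthyloxymethoxy group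
Conditions: 2,4,6-tris(4-methoxyphenyl)pyrylium tetrafluoroborate (5 mol%), degassed CH2Cl2, 450 nm LED, 0 °C
Reagents that add atoms: none
Why: The excited pyrylium salt takes one electron from ring C, the only 1-alkyl-2,4-dialkoxybenzene in 19 and its most easily oxidised site. The hole weakens C2–C5, the one cyclobutane bond that is both benzylic to ring C and allylic, and it breaks with release of ring strain to a benzylic cation at C5 and an allyl radical over C2, C1 and C6. The allyl terminus C6 then bonds to C5, a net 1,3-shift of C5 from C2 to C6 that closes the six-membered ring in a 6-endo mode (C1 and C6 of the allyl unit both lie in the new ring, so C1=C2 ends up endocyclic), and electron return from the reduced catalyst or from another molecule of 19 carries a chain. The closest known reaction type is the cation-radical vinylcyclobutane-to-cyclohexene rearrangement of aryl vinylcyclobutanes under triarylaminium salts or photoredox catalysts. C3 and C4 are not touched, so their cis relation from step 10 persists, while the C2 and C5 configurations of 19 are erased and any epimer at these centres converges. The new stereocentre C5 is under substrate control: the benzylic cation hangs on C4 of a cis-fused lactone and ring C should take the pseudo-equatorial position on the convex face, anti to the lactone carbonyl, and since the C5–C6 bond can reopen under the same conditions the more stable 4,5-trans isomer should accumulate. The step needs C2–C5 cleavage in preference to C4–C5 (which would give a poorly stabilised alpha-carbonyl radical) and to loss of C3–C4 (which would give a diene ester and erase C3/C4); localisation of the hole on ring C, allyl stabilisation at C2 and the low temperature should secure this. Acid-free photoredox conditions are preferred to tris(4-bromophenyl)aminium hexachloroantimonate, (4-BrC6H4)3N·SbCl6, to protect the ketal and the alkoxymethyl ethers.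

Step 14
Reactants: 21 2-iodoresorcinol
Product: 22 2-iodo-1,3-bis(methoxymethoxy)benzene
Conditions: MOMCl, iPr2NEt, CH2Cl2, 0 °C → rt
Reagents that add atoms: chloromethyl methyl ether, COCCl
Why: Double Williamson alkoxymethylation of two unhindered, non-chelated phenols.

Step 15
Reactants: 23 3-methyl-1-butyne; 24 pinacolborane
Product: 25 2-[(E)-3-methylbut-1-en-1-yl]-4,4,5,5-tetramethyl-1,3,2-dioxaborolane
Conditions: Cp2Zr(H)Cl (5 mol%), Et3N (10 mol%), neat, sealed tube, 60 °C
Reagents that add atoms: none
Why: Zirconium-catalysed syn hydroboration of a terminal alkyne places boron on the terminal carbon and gives the E-alkenylboronate.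

Step 16
Reactants: 22 2-iodo-1,3-bis(methoxymethoxy)benzene; 25 the E-alkenylboronate
Product: 26 1,3-bis(methoxymethoxy)-2-[(E)-3-methylbut-1-en-1-yl]benzene
Conditions: Pd(OAc)2, SPhos, K3PO4, toluene–H2O, 80 °C
Reagents that add atoms: none
Why: Suzuki–Miyaura coupling with retention of alkene geometry; a bulky biarylphosphine is chosen because the iodide has two ortho substituents.

Step 17
Reactants: 26 the ring B arene; 20 the lactone of step 13
Product: 28 hydroxy ketone: 3,4-cis-4,5-trans cyclohexene with C4 bearing the 2,4-bis(methoxymethoxy)-3-[(E)-3-methylbut-1-enyl]benzoyl group and ring A bearing a free phenol, the ketal and the menthyloxymethoxy group, via ring B aryllithium 27 (not isolated)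
Conditions: 26, n-BuLi, THF, 0 °C; then 20, THF, −78 °C; aq. NH4Cl at −78 °C
Reagents that add atoms: none
Why: Directed ortho-metalation of the symmetric arene 26 (both positions ortho to a methoxymethoxy group are equivalent), then nucleophilic acyl substitution on the aryl lactone; the hindered, ortho-substituted ketone should resist a second addition at −78 °C. No bond at C3, C4 or C5 is broken, and the cold quench is meant to prevent enolisation at C4.

Step 18
Reactants: 28 the hydroxy ketone
Product: 29 the corresponding methoxymethyl ether on ring A
Conditions: MOMCl, iPr2NEt, CH2Cl2, 0 °C → rt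
Reagents that add atoms: chloromethyl methyl ether, COCCl
Why: Alkoxymethylation of the phenol para to the masked acetyl group; as a free phenoxide it would deactivate the methyl ketone in step 21, and the weak amine base does not threaten C4.

Step 19
Reactants: 29 the ketal of step 18
Product: 30 the ring A methyl ketone (acetyl in place of the dioxolane)
Conditions: PPTS, acetone–H2O, rt
Reagents that add atoms: water, O
Why: Acid-catalysed ketal hydrolysis; the ketal of an electron-rich aryl ketone ionises far more readily than aryl alkoxymethyl ethers, so weak acid at room temperature should be selective.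

Step 20
Reactants: 8 2,4-dihydroxybenzaldehyde
Product: 31 2,4-bis(methoxymethoxy)benzaldehyde
Conditions: MOMCl (2.5 equiv), NaH, DMF, 0 °C → rt
Reagents that add atoms: chloromethyl methyl ether, COCCl
Why: Exhaustive Williamson alkoxymethylation; the stronger base is needed for the chelated 2-hydroxyl.

Step 21
Reactants: 30 the ring A methyl ketone; 31 2,4-bis(methoxymethoxy)benzaldehyde
Product: 32 fully protected artonin C (seven methoxymethyl ethers and one menthyloxymethyl ether)
Conditions: KOH, EtOH–H2O, rt
Reagents that add atoms: none
Why: Claisen–Schmidt condensation (aldol addition, then E1cB loss of water) gives the E-enone. Only the methyl group should enolise, because an enolate toward C4 would be tetrasubstituted and strongly strained between two aryl-bearing carbons.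

Step 22
Reactants: 32 fully protected artonin C
Product: 33 artonin C
Conditions: HCl (3 M aq.), MeOH–THF, rt
Reagents that add atoms: none
Why: Acid-catalysed acetal exchange with methanol removes the seven methoxymethyl groups and the menthyloxymethyl group in one operation; room temperature and short contact are chosen so that the 2'-hydroxychalcone does not close to a flavanone and the styrenyl alkene does not add solvent.

## Compound list

1 | 2,4-dihydroxyacetophenone | CC(=O)c1ccc(O)cc1O | starting material
2 | 1-[2-hydroxy-4-{[2-(trimethylsilyl)ethoxy]methoxy}phenyl]ethan-1-one | CC(=O)c1ccc(OCOCC[Si](C)(C)C)cc1O | intermediate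
3 | 1-[2-({[(1R,2S,5R)-2-isopropyl-5-methylcyclohexyl]oxy}methoxy)-4-{[2-(trimethylsilyl)ethoxy]methoxy}phenyl]ethan-1-one | CC(=O)c1ccc(OCOCC[Si](C)(C)C)cc1OCO[C@@H]1C[C@H](C)CC[C@H]1C(C)C | intermediate
4 | 2-methyl-2-[2-(menthyloxymethoxy)-4-{[2-(trimethylsilyl)ethoxy]methoxy}phenyl]-1,3-dioxolane | CC1(OCCO1)c2ccc(OCOCC[Si](C)(C)C)cc2OCO[C@@H]3C[C@H](C)CC[C@H]3C(C)C | intermediate
5 | aryllithium of 4, lithium between the two alkoxymethoxy groups | CC1(OCCO1)c2ccc(OCOCC[Si](C)(C)C)c([Li])c2OCO[C@@H]3C[C@H](C)CC[C@H]3C(C)C | intermediate
6 | 2-(menthyloxymethoxy)-3-(2-methyl-1,3-dioxolan-2-yl)-6-{[2-(trimethylsilyl)ethoxy]methoxy}benzaldehyde | CC1(OCCO1)c2ccc(OCOCC[Si](C)(C)C)c(C=O)c2OCO[C@@H]3C[C@H](C)CC[C@H]3C(C)C | intermediate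
7 | 6-hydroxy-2-(menthyloxymethoxy)-3-(2-methyl-1,3-dioxolan-2-yl)benzaldehyde | CC1(OCCO1)c2ccc(O)c(C=O)c2OCO[C@@H]3C[C@H](C)CC[C@H]3C(C)C | intermediate
8 | 2,4-dihydroxybenzaldehyde | O=Cc1ccc(O)cc1O | starting material
9 | 2-hydroxy-4-(methoxymethoxy)benzaldehyde | O=Cc1ccc(OCOC)cc1O | intermediate
10 | [2-formyl-5-(methoxymethoxy)phenoxy]acetic acid | O=Cc1ccc(OCOC)cc1OCC(=O)O | intermediate
11 | (2-methylallyl)triphenylphosphonium chloride | C=C(C)C[P+](c1ccccc1)(c1ccccc1)c1ccccc1.[Cl-] | starting material
12 | (2-methylallylidene)triphenylphosphorane | C=C(C)C=P(c1ccccc1)(c1ccccc1)c1ccccc1 | intermediate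
13 | {2-[(1E)-3-methylbuta-1,3-dien-1-yl]-5-(methoxymethoxy)phenoxy}acetic acid | C=C(C)/C=C/c1ccc(OCOC)cc1OCC(=O)O | intermediate
14 | aryl ester of 7 with acid 13 | CC1(OCCO1)c2ccc(OC(=O)COc3cc(OCOC)ccc3/C=C/C(C)=C)c(C=O)c2OCO[C@@H]4C[C@H](C)CC[C@H]4C(C)C | intermediate
15 | 5-(menthyloxymethoxy)-6-(2-methyl-1,3-dioxolan-2-yl)-3-{2-[(1E)-3-methylbuta-1,3-dien-1-yl]-5-(methoxymethoxy)phenoxy}-2H-chromen-2-one | O=C1Oc2ccc(C3(C)OCCO3)c(OCO[C@@H]4C[C@H](C)CC[C@H]4C(C)C)c2C=C1Oc5cc(OCOC)ccc5/C=C/C(C)=C | intermediate
16 | pentacyclic photoadduct (dihydrocoumarin, cyclobutane and dihydrobenzofuran fused; isopropenyl on C2), core configuration leading to the target | C=C(C)[C@@H]1[C@@H]2c3c(OC(=O)[C@@]24Oc5cc(OCOC)ccc5[C@@H]14)ccc(C6(C)OCCO6)c3OCO[C@@H]7C[C@H](C)CC[C@H]7C(C)C | intermediate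
17 | samarium enolate of the lactone after loss of the ring C aryloxide from C4; the enolate oxygen and the ring C phenoxide oxygen each carry an SmI2 group of trivalent samarium | C=C(C)[C@@H]1[C@@H]2c3c(OC(O[Sm](I)I)=C2[C@H]1c4ccc(OCOC)cc4O[Sm](I)I)ccc(C5(C)OCCO5)c3OCO[C@@H]6C[C@H](C)CC[C@H]6C(C)C | intermediate
18 | isopropenylcyclobutane fused to the ring A dihydrocoumarin, with 2-hydroxy-4-(methoxymethoxy)phenyl on C5 | C=C(C)[C@@H]1[C@@H]2c3c(OC(=O)[C@@H]2[C@H]1c4ccc(OCOC)cc4O)ccc(C5(C)OCCO5)c3OCO[C@@H]6C[C@H](C)CC[C@H]6C(C)C | intermediate
19 | key-step precursor: isopropenylcyclobutane fused to the ring A dihydrocoumarin, with 2,4-bis(methoxymethoxy)phenyl on C5 | C=C(C)[C@@H]1[C@@H]2c3c(OC(=O)[C@@H]2[C@H]1c4ccc(OCOC)cc4OCOC)ccc(C5(C)OCCO5)c3OCO[C@@H]6C[C@H](C)CC[C@H]6C(C)C | intermediate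
20 | key-step product: cis-fused tetrahydrobenzo[c]chromenone with ring C on C5 trans to the lactone carbonyl | CC1=C[C@@H]2c3c(OC(=O)[C@@H]2[C@@H](c4ccc(OCOC)cc4OCOC)C1)ccc(C5(C)OCCO5)c3OCO[C@@H]6C[C@H](C)CC[C@H]6C(C)C | intermediate
21 | 2-iodoresorcinol | Oc1cccc(O)c1I | starting material
22 | 2-iodo-1,3-bis(methoxymethoxy)benzene | COCOc1cccc(OCOC)c1I | intermediate
23 | 3-methyl-1-butyne | C#CC(C)C | starting material
24 | pinacolborane | CC1(C)O[BH]OC1(C)C | starting material
25 | 2-[(E)-3-methylbut-1-en-1-yl]-4,4,5,5-tetramethyl-1,3,2-dioxaborolane | CC(C)/C=C/B1OC(C)(C)C(C)(C)O1 | intermediate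
26 | 1,3-bis(methoxymethoxy)-2-[(E)-3-methylbut-1-en-1-yl]benzene | COCOc1cccc(OCOC)c1/C=C/C(C)C | intermediate
27 | 2,4-bis(methoxymethoxy)-3-[(E)-3-methylbut-1-en-1-yl]phenyllithium | COCOc1ccc([Li])c(OCOC)c1/C=C/C(C)C | intermediate
28 | hydroxy ketone from lactone opening (ring A phenol free, ketal and menthyloxymethoxy retained) | CC1=C[C@H](c2c(O)ccc(C3(C)OCCO3)c2OCO[C@@H]4C[C@H](C)CC[C@H]4C(C)C)[C@H](C(=O)c5ccc(OCOC)c(/C=C/C(C)C)c5OCOC)[C@@H](c6ccc(OCOC)cc6OCOC)C1 | intermediate
29 | methoxymethyl ether of 28 | CC1=C[C@H](c2c(OCOC)ccc(C3(C)OCCO3)c2OCO[C@@H]4C[C@H](C)CC[C@H]4C(C)C)[C@H](C(=O)c5ccc(OCOC)c(/C=C/C(C)C)c5OCOC)[C@@H](c6ccc(OCOC)cc6OCOC)C1 | intermediate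
30 | ring A methyl ketone | CC1=C[C@H](c2c(OCOC)ccc(C(C)=O)c2OCO[C@@H]4C[C@H](C)CC[C@H]4C(C)C)[C@H](C(=O)c5ccc(OCOC)c(/C=C/C(C)C)c5OCOC)[C@@H](c6ccc(OCOC)cc6OCOC)C1 | intermediate
31 | 2,4-bis(methoxymethoxy)benzaldehyde | O=Cc1ccc(OCOC)cc1OCOC | intermediate
32 | fully protected artonin C | CC1=C[C@H](c2c(OCOC)ccc(C(=O)/C=C/c3ccc(OCOC)cc3OCOC)c2OCO[C@@H]4C[C@H](C)CC[C@H]4C(C)C)[C@H](C(=O)c5ccc(OCOC)c(/C=C/C(C)C)c5OCOC)[C@@H](c6ccc(OCOC)cc6OCOC)C1 | intermediate
33 | artonin C | CC1=C[C@H](c2c(O)ccc(C(=O)/C=C/c3ccc(O)cc3O)c2O)[C@H](C(=O)c2ccc(O)c(/C=C/C(C)C)c2O)[C@@H](c2ccc(O)cc2O)C1 | target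

## Step count and risks

Total: 22 steps. Longest linear sequence: 15 steps (steps 1–5, 9–13, 17–19, 21 and 22).

**Step 13 (key step).** The ring-opened radical cation may lose a second ring bond (C3–C4) before it recloses. That would pass through a diene ester and erase C3/C4 and the diastereomeric purity. Reclosure at C5 may also show poor facial selectivity, and traces of acid may cost the ketal.
Fallback: leave the radical-cation route and reach 20 by a thermal intramolecular Diels–Alder reaction. Set out from 7. Wittig reaction with ylide 12 should give the ring A dienyl phenol F1. It is esterified at once (EDC, DMAP) with (E)-3-[2,4-bis(methoxymethoxy)phenyl]acrylic acid F2, made from 31 and malonic acid by Knoevenagel–Doebner condensation, to give the dienyl cinnamate F3. Heating F3 in toluene (sealed tube, 160–180 °C, BHT) should close C3–C4 and C5–C6 at once; the E-cinnamate geometry gives the 4,5-trans relation, and the planar aryl ester tether should favour the cis ring fusion. The product is 20 together with the diastereomer of mirror-image core F4, which is removed by chromatography. The route is rejoined at 20.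

**Step 10.** The intermediate biradical may close at the far allyl terminus to a six-membered ring. The electron-rich diene may be lost to geometric isomerisation, to oligomerisation or to one-electron oxidation by the excited sensitiser. The two menthyl-distinguished diastereomers may be hard to separate.
Fallback: take the diene out of the photochemical step. Set out from 10. Wittig reaction of its carboxylate with Ph3P=CHC(O)CH3 should give the enone acid F5, which is condensed with 7 as in step 9 to the coumarin F6; loss of water makes the aldol closure onto the aldehyde irreversible, whereas conjugate addition to the enone can revert. The same sensitised cycloaddition should give the acetylcyclobutane F7, which has no allyl terminus to close on, and the diastereomer of mirror-image core F8, which is removed. Wittig methylenation of F7 with Ph3P=CH2 at 0 °C returns to 16.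

**Step 11.** The ketyl may open the cyclobutane by carbon–carbon scission in competition with loss of the aryloxide, or the lactone may be reduced too slowly. If C4 epimerises in the basic mixture, the acyl group may migrate to the freed ring C phenoxide.
Fallback: run the cleavage at the aldehyde oxidation level, where electron transfer is much easier. Set out from 16. Reduction with i-Bu2AlH at −78 °C should give the lactol F9. SmI2 in THF–MeOH at −78 °C without HMPA should cleave the alpha-aryloxy aldehyde that is in equilibrium with F9, and the product should close to the lactol F10, which keeps the free aldehyde, and with it epimerisation at C4, at a low level. Oxidation of the lactol with catalytic Pr4N[RuO4] and N-methylmorpholine N-oxide returns to 18.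

**Step 17.** A second aryllithium may add to the ketone. The aryllithium may also deprotonate C4 of the aryl lactone, which can then lose the phenoxide to a ketene, so that re-addition and protonation leave C4 uncontrolled; deprotonation of the product ketone would have the same effect.
Fallback: pass through a Weinreb amide. Set out from 20. MeNH(OMe)·HCl with i-PrMgCl should open the lactone to the hydroxy Weinreb amide F11, and MOMCl with iPr2NEt gives its methoxymethyl ether F12. Addition of aryllithium 27 to F12 stops at the ketone and returns to the route at 29.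

**Step 21.** During the long exposure to hydroxide C4 may epimerise to the 3,4-trans-4,5-cis isomer, and the aldol addition may reverse.
Fallback: a kinetic two-step aldol condensation. Set out from 30. LiN(SiMe3)2 at −78 °C deprotonates the methyl group, and addition of 31 should give the beta-hydroxy ketone F13 as a mixture at the carbinol carbon. Mesylation (MsCl, Et3N) and elimination with DBU at 0 °C return to 32.

## Further compounds

F1 | step 13 | 6-hydroxy ring A dienyl phenol: 3-(menthyloxymethoxy)-4-(2-methyl-1,3-dioxolan-2-yl)-2-[(1E)-3-methylbuta-1,3-dien-1-yl]phenol | C=C(C)/C=C/c1c(O)ccc(C2(C)OCCO2)c1OCO[C@@H]3C[C@H](C)CC[C@H]3C(C)C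
F2 | step 13 | (E)-3-[2,4-bis(methoxymethoxy)phenyl]acrylic acid | OC(=O)/C=C/c1ccc(OCOC)cc1OCOC
F3 | step 13 | aryl cinnamate of F1 with F2 | C=C(C)/C=C/c1c(OC(=O)/C=C/c2ccc(OCOC)cc2OCOC)ccc(C3(C)OCCO3)c1OCO[C@@H]4C[C@H](C)CC[C@H]4C(C)C
F4 | step 13 | diastereomer of 20 with the mirror-image core | CC1=C[C@H]2c3c(OC(=O)[C@H]2[C@H](c4ccc(OCOC)cc4OCOC)C1)ccc(C5(C)OCCO5)c3OCO[C@@H]6C[C@H](C)CC[C@H]6C(C)C
F5 | step 10 | {5-(methoxymethoxy)-2-[(1E)-3-oxobut-1-en-1-yl]phenoxy}acetic acid | CC(=O)/C=C/c1ccc(OCOC)cc1OCC(=O)O
F6 | step 10 | 3-aryloxycoumarin analogue of 15 with an (E)-3-oxobut-1-enyl group in place of the diene | O=C1Oc2ccc(C3(C)OCCO3)c(OCO[C@@H]4C[C@H](C)CC[C@H]4C(C)C)c2C=C1Oc5cc(OCOC)ccc5/C=C/C(C)=O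
F7 | step 10 | pentacyclic photoadduct with acetyl on C2 in place of isopropenyl | CC(=O)[C@@H]1[C@@H]2c3c(OC(=O)[C@@]24Oc5cc(OCOC)ccc5[C@@H]14)ccc(C6(C)OCCO6)c3OCO[C@@H]7C[C@H](C)CC[C@H]7C(C)C
F8 | step 10 | diastereomer of F7 with the mirror-image core | CC(=O)[C@H]1[C@H]2c3c(OC(=O)[C@]24Oc5cc(OCOC)ccc5[C@H]14)ccc(C6(C)OCCO6)c3OCO[C@@H]7C[C@H](C)CC[C@H]7C(C)C
F9 | step 11 | lactol of 16 (mixture at the hemiacetal carbon) | C=C(C)[C@@H]1[C@@H]2c3c(OC(O)[C@@]24Oc5cc(OCOC)ccc5[C@@H]14)ccc(C6(C)OCCO6)c3OCO[C@@H]7C[C@H](C)CC[C@H]7C(C)C
F10 | step 11 | lactol of 18 (mixture at the hemiacetal carbon) | C=C(C)[C@@H]1[C@@H]2c3c(OC(O)[C@@H]2[C@H]1c4ccc(OCOC)cc4O)ccc(C5(C)OCCO5)c3OCO[C@@H]6C[C@H](C)CC[C@H]6C(C)C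
F11 | step 17 | hydroxy Weinreb amide from 20 | CC1=C[C@H](c2c(O)ccc(C3(C)OCCO3)c2OCO[C@@H]4C[C@H](C)CC[C@H]4C(C)C)[C@H](C(=O)N(C)OC)[C@@H](c6ccc(OCOC)cc6OCOC)C1
F12 | step 17 | methoxymethyl ether of F11 | CC1=C[C@H](c2c(OCOC)ccc(C3(C)OCCO3)c2OCO[C@@H]4C[C@H](C)CC[C@H]4C(C)C)[C@H](C(=O)N(C)OC)[C@@H](c6ccc(OCOC)cc6OCOC)C1
F13 | step 21 | beta-hydroxy ketone from 30 and 31 (mixture at the carbinol carbon) | CC1=C[C@H](c2c(OCOC)ccc(C(=O)CC(O)c3ccc(OCOC)cc3OCOC)c2OCO[C@@H]4C[C@H](C)CC[C@H]4C(C)C)[C@H](C(=O)c5ccc(OCOC)c(/C=C/C(C)C)c5OCOC)[C@@H](c6ccc(OCOC)cc6OCOC)C1
A1 | alternative 1 | 8-bromo-5-(tert-butyldimethylsilyloxy)-2-{2,4-bis(tert-butyldimethylsilyloxy)-3-[(E)-3-methylbut-1-enyl]phenyl}chromenylium cation | CC(C)/C=C/c1c(O[Si](C)(C)C(C)(C)C)ccc(-c2ccc3c(O[Si](C)(C)C(C)(C)C)ccc(Br)c3[o+]2)c1O[Si](C)(C)C(C)(C)C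
A2 | alternative 1 | (1E,3E)-1-trimethylsilyl-2-methyl-4-[2,4-bis(tert-butyldimethylsilyloxy)phenyl]buta-1,3-diene | C[Si](C)(C)/C=C(C)/C=C/c1ccc(O[Si](C)(C)C(C)(C)C)cc1O[Si](C)(C)C(C)(C)C
A3 | alternative 1 | C2-silyl cyclohexene with the C1–C6 double bond, open hydroxy ketone form | C[Si](C)(C)[C@H]1[C@H](c2c(O[Si](C)(C)C(C)(C)C)ccc(Br)c2O)[C@H](C(=O)c2ccc(O[Si](C)(C)C(C)(C)C)c(/C=C/C(C)C)c2O[Si](C)(C)C(C)(C)C)[C@@H](c2ccc(O[Si](C)(C)C(C)(C)C)cc2O[Si](C)(C)C(C)(C)C)C=C1C
A4 | alternative 2 | 6-methyl-4-(ring A aryl)-3-(ring B aroyl)-2H-pyran-2-one | Cc1cc(-c2c(OCOC)ccc(C(C)=O)c2OCOC)c(C(=O)c2ccc(OCOC)c(/C=C/C(C)C)c2OCOC)c(=O)o1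
A5 | alternative 2 | 2,4-bis(methoxymethoxy)styrene | C=Cc1ccc(OCOC)cc1OCOC
A6 | alternative 2 | bridged bicyclic lactone with the C2–C3 double bond | C[C@]12C=C(c3c(OCOC)ccc(C(C)=O)c3OCOC)[C@](C(=O)c3ccc(OCOC)c(/C=C/C(C)C)c3OCOC)(C(=O)O1)[C@@H](c1ccc(OCOC)cc1OCOC)C2
A7 | alternative 3 | cross-conjugated dienone with ring A and a phenylsulfonyl group on one enone arm and ring C on the other | O=C(/C=C/c1ccc(OCOC)cc1OCOC)C(=Cc1c(OCOC)ccc(C2(C)OCCO2)c1OCOC)S(=O)(=O)c1ccccc1
A8 | alternative 3 | allyl 3-{2,4-bis(methoxymethoxy)-3-[(E)-3-methylbut-1-enyl]phenyl}-3-oxopropanoate | C=CCOC(=O)CC(=O)c1ccc(OCOC)c(/C=C/C(C)C)c1OCOC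
A9 | alternative 3 | 3,5-trans-diaryl-4-aroyl-4-allyloxycarbonyl-2-sulfonylcyclohexanone | O=C1[C@@H](S(=O)(=O)c2ccccc2)[C@H](c2c(OCOC)ccc(C3(C)OCCO3)c2OCOC)[C@](C(=O)OCC=C)(C(=O)c2ccc(OCOC)c(/C=C/C(C)C)c2OCOC)[C@@H](c2ccc(OCOC)cc2OCOC)C1
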